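## Retrosynthetic overview

- The target is traced back, by hydrodebromination and by invertive hydration at allylic C6 of a C1–C6 oxirane, to the epoxide of a 4-bromo-1-(benzoyloxymethyl)cyclohexa-1,3-diene cis-5,6-diacetate. Epoxidation anti to the two acetates sets C1 and C6 in one event, relayed from C2/C3, and the C4 bromine blocks the second alkene and the SN2' site.
- Key disconnection C1–C7 (ring carbon to CH2O carbon): an enantiotopic-group-selective Suzuki–Miyaura coupling of meso-3,6-dibromocyclohexa-3,5-diene-1,2-diol with potassium (acetoxymethyl)trifluoroborate. It forms the bond and fixes the absolute configuration of C2/C3 in the same operation.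
- Enabling feature: with C1–C6 at the alkene level, ring carbons C1 and C4 flank the cis-dioxygenated C2–C3 unit symmetrically. As the two C–Br carbons of the meso diene they are enantiotopic (mirror plane through the midpoints of C2–C3 and C5–C6).
- Rings: the six-membered carbocycle is the benzene ring of 1,4-dibromobenzene, dearomatised by enzymatic cis-dihydroxylation and never opened. The only ring formed afterwards is the temporary oxirane (step 4), opened again in step 5.

Key step: step 2

Remarks on the chemistry: locants C1–C7 in the explanatory text are those of the target (C1 = carbinol carbon bearing the CH2O carbon C7, C2/C3 = acetoxy carbons, C4=C5 = alkene, C6 = secondary carbinol carbon); compound names carry their own systematic locants. The cis-dihydrodiol intermediates aromatise with acid or heat, so they are kept cold and acid-free and are carried on promptly.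

## Route

Step 1
Reactants: 1 1,4-dibromobenzene
Product: 2 meso-(1R,2S)-3,6-dibromocyclohexa-3,5-diene-1,2-diol
Conditions: E. coli JM109(pDTG601A) whole cells (toluene dioxygenase), air, glucose, phosphate buffer pH 7.2, 30 °C
Reagents that add atoms: dioxygen, O=O
Why: Enzymatic dearomatising cis-dihydroxylation by a Rieske-type non-heme iron arene dioxygenase (toluene dioxygenase): both atoms of one O2 are delivered to the same face of the 2,3-bond, which makes the two carbinol carbons cis, and because the product is meso no enantioselectivity is asked of the enzyme.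

Step 2
Reactants: 2 meso-(1R,2S)-3,6-dibromocyclohexa-3,5-diene-1,2-diol; 3 potassium (acetoxymethyl)trifluoroborate
Product: 5 (1S,2S)-3-bromo-6-(hydroxymethyl)cyclohexa-3,5-diene-1,2-diol, via dienediol acetate 4 (not isolated)
Conditions: Pd(OAc)2 (5 mol %), one antipode of sodium 2'-(dicyclohexylphosphino)-2,6-dimethoxybiphenyl-3-sulfonate (sSPhos, 10 mol %), K3PO4, THF/H2O, 60 °C; then K2CO3 (cat.), MeOH, 0 °C to rt
Reagents that add atoms: none
Why: Proposed new method: zerovalent palladium carrying one antipode of the axially chiral sulfonated biarylphosphine sSPhos should insert irreversibly into one of the two enantiotopic alkenyl C–Br bonds of meso-2, the acetoxymethyl group is then transferred from boron (the trifluoroborate is hydrolysed in situ) and reductive elimination forms the C1–C7 bond, after which methanolysis frees the primary alcohol. The closest known reaction types are the Suzuki–Miyaura coupling of alkenyl and aryl bromides with acetoxymethyl- and alkoxymethyltrifluoroborates under dialkylbiarylphosphine ligands and the enantioselective desymmetrising Suzuki–Miyaura coupling of meso or prochiral bis(triflates) and bis(halides) with chiral monophosphines, enantiopure sSPhos among them; neither has been shown on a meso 1,4-dibromodiene or with an sp3 boron partner in the desymmetrising mode. No ring is closed and no new stereogenic atom is made: the ligand axis (catalyst control) decides which terminus reacts and so turns the meso (1R,2S) pair of carbinol carbons into the (1S,2S) pair that ends as C3 and C2 of the target. The sulfonate of the ligand is expected to hydrogen-bond, or to be bridged by potassium, to the allylic hydroxyl next to the C–Br bond that reacts, which makes the two diastereomeric insertion transition states differ; this is why the diol is left unprotected. The step needs enantiotopic-group selectivity and mono- over bis-coupling: the first coupling replaces bromine by an alkyl group, which makes the diene more electron-rich and the second insertion slower, and whatever second coupling occurs should consume mainly the minor enantiomer of 5 and raise the enantiomeric purity of the rest. The ligand antipode that leads to the (1S,2S) series is fixed in the first run, both antipodes being available.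

Step 3
Reactants: 5 (1S,2S)-3-bromo-6-(hydroxymethyl)cyclohexa-3,5-diene-1,2-diol
Product: 7 [(5S,6S)-5,6-bis(acetyloxy)-4-bromocyclohexa-1,3-dien-1-yl]methyl benzoate, via diol benzoate 6 (not isolated)
Conditions: BzCl (1.05 equiv), 2,4,6-collidine, CH2Cl2, −78 °C; then Ac2O, DMAP (cat.), pyridine, 0 °C
Reagents that add atoms: benzoyl chloride, O=C(Cl)c1ccccc1; acetic anhydride, CC(=O)OC(C)=O
Why: Selective acylation: benzoyl chloride with a hindered pyridine base at −78 °C esterifies the primary allylic hydroxyl well before the two secondary ones, and acetylation in the same flask caps the diol before 1,3-acyl migration can scramble the esters; no stereocenter is touched.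

Step 4
Reactants: 7 [(5S,6S)-5,6-bis(acetyloxy)-4-bromocyclohexa-1,3-dien-1-yl]methyl benzoate
Product: 8 [(1R,2R,3S,6R)-2,3-bis(acetyloxy)-4-bromo-7-oxabicyclo[4.1.0]hept-4-en-1-yl]methyl benzoate
Conditions: mCPBA, Na2HPO4, CH2Cl2, 0 °C to rt
Reagents that add atoms: 3-chloroperoxybenzoic acid (mCPBA), OOC(=O)c1cccc(Cl)c1
Why: Prilezhaev epoxidation: the electrophilic peracid should take the trisubstituted C1=C6 alkene, since the C4=C5 alkene is deactivated by its bromine, and approach from the face opposite the two cis acetoxy groups (the C2 acetoxy group, pseudoaxial to avoid allylic strain with the C1 substituent, covers the other face), so that C1 and C6 are set together by substrate control from C2/C3.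

Step 5
Reactants: 8 [(1R,2R,3S,6R)-2,3-bis(acetyloxy)-4-bromo-7-oxabicyclo[4.1.0]hept-4-en-1-yl]methyl benzoate
Product: 9 [(1R,2R,3S,6S)-2,3-bis(acetyloxy)-4-bromo-1,6-dihydroxycyclohex-4-en-1-yl]methyl benzoate
Conditions: HClO4 (cat.), THF/H2O, 0 °C
Reagents that add atoms: water, O
Why: Acid-catalysed trans-opening (hydration) of a vinyl oxirane: water should attack the protonated oxirane at the allylic carbon C6 with inversion, because C1 is quaternary and flanked by two electron-poor oxygenated carbons and the SN2' terminus C4 carries bromine, which puts the C6 hydroxyl on the face of the acetates and leaves the C1 oxygen, with retained configuration, as the tertiary alcohol.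

Step 6
Reactants: 9 [(1R,2R,3S,6S)-2,3-bis(acetyloxy)-4-bromo-1,6-dihydroxycyclohex-4-en-1-yl]methyl benzoate
Product: 10 [(1R,2R,3R,6S)-2,3-bis(acetyloxy)-1,6-dihydroxycyclohex-4-en-1-yl]methyl benzoate
Conditions: Bu3SnH, AIBN (cat.), toluene, 80 °C
Reagents that add atoms: none
Why: Radical-chain hydrodebromination (tin hydride reduction of an alkenyl bromide): the alkenyl radical formed by bromine abstraction is trapped by Bu3SnH much faster than it can rearrange, no stereocenter is involved, and esters and free hydroxyls are inert to the conditions.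

## Compound list

1 | 1,4-dibromobenzene | Brc1ccc(Br)cc1 | starting material
2 | meso-(1R,2S)-3,6-dibromocyclohexa-3,5-diene-1,2-diol (cis-diol) | O[C@@H]1[C@H](O)C(Br)=CC=C1Br | intermediate
3 | potassium (acetoxymethyl)trifluoroborate | CC(=O)OC[B-](F)(F)F.[K+] | starting material
4 | [(5S,6S)-4-bromo-5,6-dihydroxycyclohexa-1,3-dien-1-yl]methyl acetate | O[C@@H]1[C@H](O)C(Br)=CC=C1COC(C)=O | intermediate (not isolated)
5 | (1S,2S)-3-bromo-6-(hydroxymethyl)cyclohexa-3,5-diene-1,2-diol | O[C@@H]1[C@H](O)C(Br)=CC=C1CO | intermediate
6 | [(5S,6S)-4-bromo-5,6-dihydroxycyclohexa-1,3-dien-1-yl]methyl benzoate | O[C@@H]1[C@H](O)C(Br)=CC=C1COC(=O)c1ccccc1 | intermediate (not isolated)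
7 | [(5S,6S)-5,6-bis(acetyloxy)-4-bromocyclohexa-1,3-dien-1-yl]methyl benzoate | CC(=O)O[C@@H]1[C@H](OC(C)=O)C(Br)=CC=C1COC(=O)c1ccccc1 | intermediate
8 | [(1R,2R,3S,6R)-2,3-bis(acetyloxy)-4-bromo-7-oxabicyclo[4.1.0]hept-4-en-1-yl]methyl benzoate (oxirane oxygen anti to the acetates) | CC(=O)O[C@@H]1[C@H](OC(C)=O)C(Br)=C[C@H]2O[C@@]12COC(=O)c1ccccc1 | intermediate
9 | [(1R,2R,3S,6S)-2,3-bis(acetyloxy)-4-bromo-1,6-dihydroxycyclohex-4-en-1-yl]methyl benzoate | CC(=O)O[C@@H]1[C@H](OC(C)=O)C(Br)=C[C@H](O)[C@]1(O)COC(=O)c1ccccc1 | intermediate
10 | [(1R,2R,3R,6S)-2,3-bis(acetyloxy)-1,6-dihydroxycyclohex-4-en-1-yl]methyl benzoate | CC(=O)O[C@@H]1[C@H](OC(C)=O)C=C[C@H](O)[C@]1(O)COC(=O)c1ccccc1 | target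

Total step count: 6. Longest linear sequence: 6 steps (1 to 10); 3 is purchased.

## Steps most likely to fail

Step 2 (proposed new method). What may go wrong: too little discrimination between the two enantiotopic C–Br termini, over-coupling to the bis(hydroxymethyl) diene, or transmetalation of the sp3 boron partner too slow at a temperature the dienediol tolerates. The fallback uses known chemistry and takes the absolute configuration from the enzyme instead of the palladium catalyst; it sets out from 1 and comes back to the route at 10.
- 1 is monolithiated (n-BuLi, THF, −78 °C) and iodinated (I2) to 1-bromo-4-iodobenzene F1 (also purchasable).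
- The whole-cell toluene dioxygenase oxidation of step 1, which places the larger halogen next to the diol in its usual sense, should give (1S,2R)-3-bromo-6-iodocyclohexa-3,5-diene-1,2-diol F2.
- Chemoselective hydrogenolysis of the C–I bond (H2, Pd/C, NaOAc, MeOH, 0 °C, stopped after one equivalent) gives (1R,2R)-3-bromocyclohexa-3,5-diene-1,2-diol F3, the antipode of the diol the enzyme makes from bromobenzene.
- Stille coupling with (tributylstannyl)methanol (Pd(PPh3)4, dioxane, 80 °C) forms the same C1–C7 bond and gives (1R,2S)-3-(hydroxymethyl)cyclohexa-3,5-diene-1,2-diol F4.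
- The conditions of step 3 give, through [(5R,6S)-5,6-dihydroxycyclohexa-1,3-dien-1-yl]methyl benzoate F5 (not isolated), [(5R,6S)-5,6-bis(acetyloxy)cyclohexa-1,3-dien-1-yl]methyl benzoate F6.
- The conditions of step 4, now relying on the higher substitution of the C1=C6 alkene instead of the bromine block, give [(1R,2R,3R,6R)-2,3-bis(acetyloxy)-7-oxabicyclo[4.1.0]hept-4-en-1-yl]methyl benzoate F7, and the conditions of step 5 convert F7 into 10.

Step 5. What may go wrong: participation of the C2 acetate or of the benzoate carbonyl in the opening of the protonated oxirane, acid-catalysed migration of benzoyl from the primary oxygen to the new C6 hydroxyl, or attack of water at the quaternary C1. In the fallback the C6 oxygen arrives masked and is unmasked under neutral oxidative conditions; it sets out from 8 and comes back at 9.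
- Alcoholysis of 8 with 4-methoxybenzyl alcohol (cat. BF3·OEt2, CH2Cl2, −30 °C) at the allylic carbon with inversion should give [(1R,2R,3S,6S)-2,3-bis(acetyloxy)-4-bromo-1-hydroxy-6-[(4-methoxyphenyl)methoxy]cyclohex-4-en-1-yl]methyl benzoate F8, which has no free C6 hydroxyl to accept an acyl group.
- DDQ (CH2Cl2/pH 7 buffer, 0 °C) removes the 4-methoxybenzyl group and gives 9.

Step 4. What may go wrong: epoxidation of the doubly deactivated diene so slow that loss of acetic acid (aromatisation) takes over, or poor facial selectivity. In the fallback both oxygens are added from the open face by osmylation and C6 is then inverted, with no oxirane involved; it sets out from 7 and comes back at 9.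
- Upjohn dihydroxylation (OsO4 cat., NMO, acetone/H2O, 0 °C) of the C1=C6 alkene, anti to the allylic acetate, should give the cis-diol [(1R,2R,3S,6R)-2,3-bis(acetyloxy)-4-bromo-1,6-dihydroxycyclohex-4-en-1-yl]methyl benzoate F9.
- Mitsunobu reaction at the secondary allylic hydroxyl (ClCH2CO2H, PPh3, DIAD, THF, 0 °C; the tertiary hydroxyl does not react) inverts C6 and gives [(1R,2R,3S,6S)-2,3-bis(acetyloxy)-4-bromo-6-(chloroacetyloxy)-1-hydroxycyclohex-4-en-1-yl]methyl benzoate F10.
- Thiourea (NaHCO3, EtOH, 50 °C) removes the chloroacetyl group selectively and gives 9.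

## Further compounds

F1 | step 2 | 1-bromo-4-iodobenzene | Brc1ccc(I)cc1
F2 | step 2 | (1S,2R)-3-bromo-6-iodocyclohexa-3,5-diene-1,2-diol | O[C@@H]1[C@H](O)C(I)=CC=C1Br
F3 | step 2 | (1R,2R)-3-bromocyclohexa-3,5-diene-1,2-diol | O[C@@H]1[C@H](O)C=CC=C1Br
F4 | step 2 | (1R,2S)-3-(hydroxymethyl)cyclohexa-3,5-diene-1,2-diol | O[C@@H]1[C@H](O)C=CC=C1CO
F5 | step 2 | [(5R,6S)-5,6-dihydroxycyclohexa-1,3-dien-1-yl]methyl benzoate | O[C@@H]1[C@H](O)C=CC=C1COC(=O)c1ccccc1
F6 | step 2 | [(5R,6S)-5,6-bis(acetyloxy)cyclohexa-1,3-dien-1-yl]methyl benzoate | CC(=O)O[C@@H]1[C@H](OC(C)=O)C=CC=C1COC(=O)c1ccccc1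
F7 | step 2 | [(1R,2R,3R,6R)-2,3-bis(acetyloxy)-7-oxabicyclo[4.1.0]hept-4-en-1-yl]methyl benzoate | CC(=O)O[C@@H]1[C@H](OC(C)=O)C=C[C@H]2O[C@@]12COC(=O)c1ccccc1
F8 | step 5 | [(1R,2R,3S,6S)-2,3-bis(acetyloxy)-4-bromo-1-hydroxy-6-[(4-methoxyphenyl)methoxy]cyclohex-4-en-1-yl]methyl benzoate | CC(=O)O[C@@H]1[C@H](OC(C)=O)C(Br)=C[C@H](OCc2ccc(OC)cc2)[C@]1(O)COC(=O)c1ccccc1
F9 | step 4 | [(1R,2R,3S,6R)-2,3-bis(acetyloxy)-4-bromo-1,6-dihydroxycyclohex-4-en-1-yl]methyl benzoate | CC(=O)O[C@@H]1[C@H](OC(C)=O)C(Br)=C[C@@H](O)[C@]1(O)COC(=O)c1ccccc1
F10 | step 4 | [(1R,2R,3S,6S)-2,3-bis(acetyloxy)-4-bromo-6-(chloroacetyloxy)-1-hydroxycyclohex-4-en-1-yl]methyl benzoate | CC(=O)O[C@@H]1[C@H](OC(C)=O)C(Br)=C[C@H](OC(=O)CCl)[C@]1(O)COC(=O)c1ccccc1
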